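**Assumption:** the sense of induction in step 7 is assigned from the usual Noyori/Felkin–Anh model and would be confirmed on the first run (the antipodal catalyst is used if C3 comes out R).

**Retrosynthetic overview**
1. Target 16 ⇐ DIBAL-H reduction of E-enoate 15 ⇐ Heck coupling of aryl bromide 13 with methyl acrylate.
2. Dihydrofuran ring (closed last): C2–O bond by acid-mediated, trans-selective cyclisation of phenol alcohol 12; C3 is set by hydrogenation of racemic ketone 11 under dynamic kinetic resolution.
3. 11 ⇐ Friedel–Crafts acyl transfer from lactone 10 to veratrole (C2–aryl bond).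
4. 10 ⇐ oxidative 1,2-aryl shift with lactonisation of o-hydroxypropiophenone 7 (C3–aryl bond; the lactone ring is formed first and opened in step 6).
5. 7 ⇐ veratrole by ortho-lithiation/propanoylation, chelation-directed O-demethylation and para-bromination; veratrole ⇐ catechol (both arenes).

**Route**

Step 1
Reactants: 1 catechol
Product: 2 veratrole (1,2-dimethoxybenzene)
Conditions: MeI (2.5 equiv), K2CO3 (2.5 equiv), acetone, reflux
Reagents that add atoms: iodomethane CI
Why: Double Williamson O-methylation (SN2) of the two phenols; no stereocentre is involved.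

Step 2
Reactants: 2 veratrole; 3 N-methoxy-N-methylpropanamide
Product: 5 1-(2,3-dimethoxyphenyl)propan-1-one, via (2,3-dimethoxyphenyl)lithium 4 (not isolated)
Conditions: n-BuLi (1.1 equiv), TMEDA, THF, 0 °C; then 3, −78 → 0 °C; aq. HCl
Reagents that add atoms: none
Why: Directed ortho-metalation of veratrole at C3 followed by Weinreb ketone synthesis, where the chelated tetrahedral intermediate prevents over-addition.

Step 3
Reactants: 5 1-(2,3-dimethoxyphenyl)propan-1-one
Product: 6 1-(2-hydroxy-3-methoxyphenyl)propan-1-one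
Conditions: BCl3 (1.2 equiv), CH2Cl2, −78 → 0 °C; H2O
Reagents that add atoms: none
Why: Chelation-controlled Lewis-acid ether cleavage: BCl3 bound to the ketone oxygen cleaves only the ortho methoxy group through a six-membered chelate.

Step 4
Reactants: 6 1-(2-hydroxy-3-methoxyphenyl)propan-1-one
Product: 7 1-(5-bromo-2-hydroxy-3-methoxyphenyl)propan-1-one
Conditions: Br2 (1.05 equiv), NaOAc, AcOH, rt
Reagents that add atoms: bromine BrBr
Why: Electrophilic aromatic bromination para to the free phenol (the same selectivity as o-vanillin to 5-bromo-o-vanillin), with the acetate buffer suppressing acid-catalysed α-bromination.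

Step 5
Reactants: 7 1-(5-bromo-2-hydroxy-3-methoxyphenyl)propan-1-one
Product: 10 rac-5-bromo-7-methoxy-3-methyl-1-benzofuran-2(3H)-one, via dimethyl ketal 8 (not isolated), via cyclic ortho ester 9 (not isolated)
Conditions: PhI(OAc)2 (1.2 equiv), H2SO4 (2 equiv), HC(OMe)3, 25–50 °C; then 1 M HCl, THF, rt
Reagents that add atoms: water O
Why: Proposed new method: an oxidative 1,2-aryl shift on an unprotected ortho-hydroxyaryl ethyl ketone in which the phenol itself ends the cascade – HC(OMe)3/H+ converts 7 into ketal 8, whose enol ether is attacked at C-α by PhI(OAc)2, the electron-rich 2-hydroxyaryl group then migrates from C1 to C2 through a phenonium ion as PhI leaves (this creates the aryl–C3 bond of the target, deliberately racemic at this stage), and the resulting dialkoxycarbenium ion is trapped 5-exo by the neighbouring OH to give ortho ester 9, which dilute acid hydrolyses to lactone 10; the closest known reaction type is the PhI(OAc)2 (or Tl(III))/HC(OMe)3 oxidative rearrangement of alkyl aryl ketones to methyl 2-arylalkanoates and the related flavanone-to-dihydrobenzofuran ring contraction, which so far use O-alkylated arenes and methanol as the terminating nucleophile.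

Step 6
Reactants: 10 rac-5-bromo-7-methoxy-3-methyl-1-benzofuran-2(3H)-one; 2 veratrole
Product: 11 rac-2-(5-bromo-2-hydroxy-3-methoxyphenyl)-1-(3,4-dimethoxyphenyl)propan-1-one
Conditions: AlCl3 (3 equiv), veratrole (3 equiv), CH2Cl2, 0 °C → rt; 1 M HCl
Reagents that add atoms: none
Why: Friedel–Crafts acylation with the strained aryl-ester lactone as acyl donor (Fries-type acyl–O cleavage on AlCl3 activation), veratrole reacting para to a methoxy group, which forms the C2–aryl bond and frees the phenol while C3 stays racemic.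

Step 7
Reactants: 11 rac-2-(5-bromo-2-hydroxy-3-methoxyphenyl)-1-(3,4-dimethoxyphenyl)propan-1-one
Product: 13 (2S,3S)-5-bromo-2-(3,4-dimethoxyphenyl)-7-methoxy-3-methyl-2,3-dihydro-1-benzofuran, via benzylic alcohol 12 (not isolated)
Conditions: H2 (10 atm), trans-RuCl2[(R)-xylBINAP][(R)-DAIPEN] (1 mol%), t-BuOK (1.5 equiv), i-PrOH, 25 °C; then HCl (4 M in dioxane, 2 equiv), CH2Cl2, 0 °C
Reagents that add atoms: none
Why: Noyori asymmetric hydrogenation under dynamic kinetic resolution – t-BuOK racemises C2 of the α-aryl ketone through its enolate while the (R,R)-catalyst (1S-selective for aryl ketones) reduces the Felkin–Anh-matched 2S enantiomer to (1S,2S)-12, fixing C3 of the target as S – followed by acid-mediated SN1 cycloetherification, in which the 3,4-dimethoxybenzyl cation is captured by the phenol anti to the C3 methyl to set C2 as S (trans).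

Step 8
Reactants: 13 (2S,3S)-5-bromo-2-(3,4-dimethoxyphenyl)-7-methoxy-3-methyl-2,3-dihydro-1-benzofuran; 14 methyl acrylate
Product: 15 methyl (2E)-3-[(2S,3S)-2-(3,4-dimethoxyphenyl)-7-methoxy-3-methyl-2,3-dihydro-1-benzofuran-5-yl]prop-2-enoate
Conditions: Pd(OAc)2 (5 mol%), P(o-tol)3 (10 mol%), K2CO3 (2 equiv), DMF, 110 °C
Reagents that add atoms: none
Why: Mizoroki–Heck reaction (oxidative addition, syn-insertion, syn-β-hydride elimination) gives the E-enoate and does not touch the benzylic ether or either stereocentre.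

Step 9
Reactants: 15 methyl (2E)-3-[(2S,3S)-2-(3,4-dimethoxyphenyl)-7-methoxy-3-methyl-2,3-dihydro-1-benzofuran-5-yl]prop-2-enoate
Product: 16 (2E)-3-[(2S,3S)-2-(3,4-dimethoxyphenyl)-7-methoxy-3-methyl-2,3-dihydro-1-benzofuran-5-yl]prop-2-en-1-ol
Conditions: DIBAL-H (2.5 equiv), CH2Cl2, −78 °C; Rochelle salt work-up
Reagents that add atoms: none
Why: Low-temperature DIBAL-H 1,2-reduction of the conjugated ester gives the allylic alcohol with the alkene geometry and ring intact, and it keeps the acid-sensitive 4-alkoxycinnamyl alcohol away from acid by making it last.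

**Compound list**
1 | catechol (benzene-1,2-diol) | Oc1ccccc1O | starting material
2 | veratrole (1,2-dimethoxybenzene) | COc1ccccc1OC | intermediate
3 | N-methoxy-N-methylpropanamide | CCC(=O)N(C)OC | starting material
4 | (2,3-dimethoxyphenyl)lithium | [Li]c1cccc(OC)c1OC | intermediate
5 | 1-(2,3-dimethoxyphenyl)propan-1-one | CCC(=O)c1cccc(OC)c1OC | intermediate
6 | 1-(2-hydroxy-3-methoxyphenyl)propan-1-one | CCC(=O)c1cccc(OC)c1O | intermediate
7 | 1-(5-bromo-2-hydroxy-3-methoxyphenyl)propan-1-one | CCC(=O)c1cc(Br)cc(OC)c1O | intermediate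
8 | 4-bromo-2-(1,1-dimethoxypropyl)-6-methoxyphenol (dimethyl ketal) | CCC(OC)(OC)c1cc(Br)cc(OC)c1O | intermediate
9 | rac-5-bromo-2,2,7-trimethoxy-3-methyl-2,3-dihydro-1-benzofuran (cyclic ortho ester) | CC1c2cc(Br)cc(OC)c2OC1(OC)OC | intermediate
10 | rac-5-bromo-7-methoxy-3-methyl-1-benzofuran-2(3H)-one | CC1C(=O)Oc2c(OC)cc(Br)cc21 | intermediate
11 | rac-2-(5-bromo-2-hydroxy-3-methoxyphenyl)-1-(3,4-dimethoxyphenyl)propan-1-one | COc1ccc(C(=O)C(C)c2cc(Br)cc(OC)c2O)cc1OC | intermediate
12 | (1S,2S)-2-(5-bromo-2-hydroxy-3-methoxyphenyl)-1-(3,4-dimethoxyphenyl)propan-1-ol | COc1ccc([C@@H](O)[C@@H](C)c2cc(Br)cc(OC)c2O)cc1OC | intermediate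
13 | (2S,3S)-5-bromo-2-(3,4-dimethoxyphenyl)-7-methoxy-3-methyl-2,3-dihydro-1-benzofuran | COc1ccc([C@H]2Oc3c(OC)cc(Br)cc3[C@@H]2C)cc1OC | intermediate
14 | methyl acrylate | C=CC(=O)OC | starting material
15 | methyl (2E)-3-[(2S,3S)-2-(3,4-dimethoxyphenyl)-7-methoxy-3-methyl-2,3-dihydro-1-benzofuran-5-yl]prop-2-enoate | COc1ccc([C@H]2Oc3c(OC)cc(/C=C/C(=O)OC)cc3[C@@H]2C)cc1OC | intermediate
16 | (2E)-3-[(2S,3S)-2-(3,4-dimethoxyphenyl)-7-methoxy-3-methyl-2,3-dihydro-1-benzofuran-5-yl]prop-2-en-1-ol | COc1ccc([C@H]2Oc3c(OC)cc(/C=C/CO)cc3[C@@H]2C)cc1OC | target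

**Step count and risk**

Total steps: 9. Longest linear sequence: 9 (1 → 2 → 5 → 6 → 7 → 10 → 11 → 13 → 15 → 16; veratrole 2 enters twice, in steps 2 and 6).

The three steps most likely to fail:

Step 5 (the proposed new rearrangement–lactonisation). The free phenol of 7 may be oxidised by the iodine(III) reagent, or it may attack C-α instead of the carbenium ion and give a 2-methylcoumaran-3-one ketal. The fallback uses known chemistry and sets out from 7. O-Benzylation (BnBr, K2CO3, DMF) gives 1-[2-(benzyloxy)-5-bromo-3-methoxyphenyl]propan-1-one F1. The established PhI(OAc)2/H2SO4/HC(OMe)3 1,2-aryl migration of alkoxyaryl ethyl ketones then gives methyl 2-[2-(benzyloxy)-5-bromo-3-methoxyphenyl]propanoate F2. BCl3 (CH2Cl2, −78 °C) removes the benzyl group to give methyl 2-(5-bromo-2-hydroxy-3-methoxyphenyl)propanoate F3, which lactonises (cat. TsOH, toluene, 80 °C) and comes back to the route at 10.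

Step 7 (dynamic kinetic resolution on a phenoxide-bearing ketone). As its potassium phenoxide, 11 may racemise too slowly or bind the catalyst, which would erode ee and conversion. The fallback sets out from 11. MOMCl/i-Pr2NEt gives 2-[5-bromo-3-methoxy-2-(methoxymethoxy)phenyl]-1-(3,4-dimethoxyphenyl)propan-1-one F7. The same Ru-catalysed hydrogenation under dynamic kinetic resolution, now on an ordinary O-protected 2-arylpropiophenone, gives (1S,2S)-2-[5-bromo-3-methoxy-2-(methoxymethoxy)phenyl]-1-(3,4-dimethoxyphenyl)propan-1-ol F8. HCl in MeOH removes the MOM group and cyclises through 12, and the route is rejoined at 13.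

Step 6 (lactone as Friedel–Crafts acyl donor). Acyl transfer may be sluggish, or the product may cyclodehydrate to the 2-aryl-3-methylbenzofuran under the Lewis acid. The fallback sets out from 10 and 2. Me3Al/MeNHOMe·HCl opens the lactone to 2-(5-bromo-2-hydroxy-3-methoxyphenyl)-N-methoxy-N-methylpropanamide F4. Veratrole 2 is brominated (NBS, MeCN) to 4-bromo-1,2-dimethoxybenzene F5 and converted (Mg, THF) into (3,4-dimethoxyphenyl)magnesium bromide F6. Three equivalents of this Grignard reagent (the first deprotonates the phenol) add to the Weinreb amide at 0 °C and the route is rejoined at 11.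

**Further compounds**
F1 | step 5 | 1-[2-(benzyloxy)-5-bromo-3-methoxyphenyl]propan-1-one | CCC(=O)c1cc(Br)cc(OC)c1OCc1ccccc1
F2 | step 5 | rac-methyl 2-[2-(benzyloxy)-5-bromo-3-methoxyphenyl]propanoate | COC(=O)C(C)c1cc(Br)cc(OC)c1OCc1ccccc1
F3 | step 5 | rac-methyl 2-(5-bromo-2-hydroxy-3-methoxyphenyl)propanoate | COC(=O)C(C)c1cc(Br)cc(OC)c1O
F4 | step 6 | rac-2-(5-bromo-2-hydroxy-3-methoxyphenyl)-N-methoxy-N-methylpropanamide | CON(C)C(=O)C(C)c1cc(Br)cc(OC)c1O
F5 | step 6 | 4-bromo-1,2-dimethoxybenzene | COc1ccc(Br)cc1OC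
F6 | step 6 | (3,4-dimethoxyphenyl)magnesium bromide | COc1ccc([Mg]Br)cc1OC
F7 | step 7 | rac-2-[5-bromo-3-methoxy-2-(methoxymethoxy)phenyl]-1-(3,4-dimethoxyphenyl)propan-1-one | COc1ccc(C(=O)C(C)c2cc(Br)cc(OC)c2OCOC)cc1OC
F8 | step 7 | (1S,2S)-2-[5-bromo-3-methoxy-2-(methoxymethoxy)phenyl]-1-(3,4-dimethoxyphenyl)propan-1-ol | COc1ccc([C@@H](O)[C@@H](C)c2cc(Br)cc(OC)c2OCOC)cc1OC
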